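## The problem

The target 18 is an open-chain compound. It is a 1-(4-methoxyphenyl)propane-1,3-diol (C1 carbinol, C2 methine, C3 oxymethylene) whose C2 carries an (E)-3-(3,4-dimethoxyphenyl)allyl branch (C4 methylene, C5=C6 styrene) and whose primary oxygen on C3 is acylated by (Z)-2-(hydroxymethyl)but-2-enoic acid; the systematic names further down use their own locants. The chain has to be assembled around C2 from three different arms, and there is no ring through which stereochemistry could be relayed. The two adjacent stereocentres, C1 (S) and C2 (S), stand anti along C1–C2–C3. C1 can control C2 by 1,2-induction in an addition to an sp2 C2, or C2 could control C1 in a ketone reduction; the first direction is taken because a secondary aryl carbinol is easier to secure as one enantiomer than an acyclic, enolisable C2 centre. Three groups do not tolerate rough treatment: the free 4-methoxybenzylic alcohol ionises under acid, the electron-rich E styrene must survive every hydride, borane and electrophile, and the Z-trisubstituted enoate is the less stable geometric isomer and carries a free allylic hydroxyl. With a free hydroxyl on C1 and an ester on O3, base invites acyl migration, so the acyl group should arrive late and the last deprotection must be close to neutral. The enabling feature is that C2 bears one hydrogen and the oxymethylene C3 next to the C1 carbinol: H–C2–C3–O is the syn adduct of H and OH across a C2=C3 methylene group, the retron of a hydroboration–oxidation of a chiral 2-methylene carbinol.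

## Retrosynthesis

18 to 17. Only the O–Si bond at C1 is cut. A triethylsilyl ether is preferred to an ester or a benzyl-type ether on this oxygen because its removal needs neither base (acyl shift from O3 to O1, Z to E isomerisation) nor strong acid or hydrogen (benzylic ionisation, loss of the styrene). Precursor 17 differs from the target by one protecting group, and the forward step has to do nothing but cleave it.

17 to 15. In the acyl part the bond between the α-carbon and its hydroxymethyl carbon is cut together with the β-C–H bond, which leaves the but-2-ynoate 15 and a one-carbon electrophile. The neighbouring cut, acylation of O3 with the preformed hydroxymethyl acid, would need that acid as a protected and configurationally fragile Z isomer, and equilibrating routes to such enoates favour E. A syn hydrometalation of the alkyne makes the Z geometry a consequence of mechanism. 15 is simpler by one alkene geometry, one carbon and one free hydroxyl. The forward reaction must add hydride in the conjugate sense with the metal on the α-carbon, must spare the ester carbonyl, and must capture the electrophile before the geometry is lost.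

15 to 13 and 14. The ester C–O bond is cut to the primary alcohol 13 and commercial but-2-ynoic acid 14. Since 13 has a single free hydroxyl, the acylation needs no site selectivity; the cut to a free 1,3-diol would rest on a primary-versus-secondary discrimination. The forward step is a carbodiimide esterification that must not add the nucleophilic catalyst to the ynoate.

13 to 11. The C2–H and C3–O bonds are cut. This turns C2 and C3 into the C2=C3 methylene group of the allylic silyl ether 11 and removes the C2 stereocentre. Against the other cuts at C2 (the C2–C4 bond by enolate chemistry, or the C1–H bond by ketone reduction) this one keeps the complete carbon skeleton, uses C1 as the only source of induction and never places a carbonyl group next to an epimerisable C2. The precursor has one stereocentre instead of two. The forward hydroboration has to be anti-selective with respect to C1, put boron on C3 and leave the C5=C6 styrene alone; one bulky dialkylborane is asked to meet all three demands.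

11 to 10 to 9. The silyl ether is traced to the S carbinol 10, and 10 to its racemate 9. Silylation before the hydroboration means that the two oxygens of the later diol are never free together. The single stereocentre of 10 is taken from the racemate by a tartrate-controlled kinetic resolution, whose sense is predictable. An enantioselective reduction of the corresponding ketone would have to tell an aryl group from a 2-substituted vinyl group. The forward resolution must consume the R alcohol and leave the remote styrene untouched.

9 to 6 and 7. The C1–C2 bond is cut to the alkenyl bromide 6 (used as its lithium derivative) and 4-methoxybenzaldehyde 7. This cut creates the carbinol and the 2-methylene unit in one operation from a non-enolisable aldehyde. The forward step must generate the alkenyl anion without deprotonating the doubly allylic C4 methylene.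

6 to 2 and 3, and 2 to 1. The C4–C5 bond is cut to the E styryl bromide 2 (as the nucleophile) and 2,3-dibromopropene 3. Its allylic bromide is displaced and its vinylic bromide is kept for the next step; direct and transposed substitution on 3 give the same product. 2 comes from commercial 3,4-dimethoxycinnamic acid 1 by exchange of the carboxyl group for bromine. The forward reactions must carry the E alkene through halogen–metal exchange unchanged.

## Roads not taken

Alternative 1: The cut lies in the acyl group. The α-carbon–hydroxymethyl bond and the β-C–H bond of A1, the O1 triethylsilyl ether of the target, are traced to the ynoate 15. In the forward sense i-Bu2AlH, moderated by N-methylmorpholine N-oxide, adds hydride to the β-carbon, and the α-aluminated enoate takes up formaldehyde.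
- Merits: the Z geometry follows from syn addition and not from an equilibrium that would favour E; the acyl unit enters as cheap 14 and is completed by one carbon; no sensitive Z acid has to be activated.
- Weak points: it says nothing about how C1 and C2 are made; it exposes an advanced ester to an aluminium hydride; and the geometry depends on trapping before the alkenylalane equilibrates.
- Comparison: this road is a part of the chosen plan and not a rival to it. A1 is the same compound as 17, and step 8 is this reaction. As a headline it is at least as good in one respect: it puts the weight on the least precedented carbon–carbon bond formation of the synthesis, and the chosen plan carries that risk in full. What the chosen plan sets against it is that the end game is only worth running once the anti C1/C2 array exists, and that the hydroboration disconnection, not the side-chain chemistry, decides how the skeleton is assembled.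

Alternative 2: The cut is the C1–H bond. The racemic α-allylated β-keto ester A2 would be reduced by a ketoreductase with NADPH, which selects one of the two rapidly interconverting C2 epimers and one carbonyl face and gives the anti hydroxy ester A3.
- Merits: both stereocentres are fixed in one catalytic step, nothing is discarded in a resolution, no organolithium reagent is needed, and A2 is one C-alkylation away from a commercial β-keto ester.
- Weak points: the enzyme must accept an aryl ketone flanked by a long unsaturated α-substituent and must give the anti isomer of the right absolute configuration, which cannot be derived from the structure and has to be found by screening. Chemical dynamic resolutions of acyclic α-alkyl β-keto esters are not reliably anti-selective, and hydrogenation with RuCl2(binap)-type catalysts would endanger the styrene. A3 is a β-hydroxy ester of an electron-rich benzylic alcohol and is open to retro-aldol cleavage and dehydration. It still needs ester reduction and differentiation of the two hydroxyls before the route could be joined at 13.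
- Comparison: in step count and material economy this road is better, reaching the oxidation level of 13 in roughly half the operations. The chosen plan sets against it that each of its two stereochemical events follows an empirical rule of known sense (the tartrate mnemonic and the anti rule for bulky boranes), so that no selectivity has to be discovered.

Alternative 3: The cut is the C2–C4 bond. The ester A4, (R)-1-(3,4-dimethoxyphenyl)allyl (S)-3-hydroxy-3-(4-methoxyphenyl)propanoate, would be converted by lithium diisopropylamide (two equivalents) into its dianion, which rearranges in a [3,3] sense through a chair to the anti acid A5.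
- Merits: the stereo-determining step also forges a skeletal carbon–carbon bond and sets the E geometry of C5=C6 through the equatorial aryl group; the C1 hydroxyl, as its alkoxide, needs no protecting group and directs the enolate face; and the route is convergent.
- Weak points: two enantioenriched carbinols are required, although the allylic one is destroyed in the rearrangement and serves only to match the chair to the facial bias of the enolate. A4 is an ester of a 1-(3,4-dimethoxyphenyl)allyl alcohol, which ionises and transposes to the cinnamyl isomer easily. Under two equivalents of amide base, β-elimination and retro-aldol cleavage of the hydroxy ester compete. A5 must still be reduced and its hydroxyls differentiated.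
- Comparison: in convergence and in the bond-forming content of its key step this road is better, since the chosen key step builds no skeletal bond and follows a linear organometallic assembly with a resolution. The chosen plan sets against it robust intermediates, a single chiral reagent, and the absence of a labile allylic ester under strong base.

Key step: step 6

Remark on the chemistry: C1 is taken from racemic 9 by kinetic resolution. It is assumed that the tartrate mnemonic for secondary allylic alcohols holds with the 4-methoxyphenyl group as the carbinol substituent; aryl outranks the alkenyl carbon in the CIP sense, so the alcohol recovered with L-(+)-tartrate is S.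

## Route

Step 1
Reactants: 1 (E)-3-(3,4-dimethoxyphenyl)prop-2-enoic acid
Product: 2 (E)-4-(2-bromoethenyl)-1,2-dimethoxybenzene
Conditions: NBS (1.05 equiv), LiOAc (0.1 equiv), MeCN–H2O 19:1, rt
Reagents that add atoms: N-bromosuccinimide, O=C1CCC(=O)N1Br
Why: Catalytic Hunsdiecker-type bromodecarboxylation of a cinnamic acid: electrophilic bromine adds at the carboxyl-bearing carbon of the electron-rich alkene and the benzylic cation (or β-lactone) loses CO2 to give the favoured E bromoalkene; the alkene is more nucleophilic than the dimethoxyarene ring, so ring bromination should stay minor.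

Step 2
Reactants: 2 (E)-4-(2-bromoethenyl)-1,2-dimethoxybenzene; 3 2,3-dibromoprop-1-ene
Product: 6 (E)-4-(4-bromopenta-1,4-dien-1-yl)-1,2-dimethoxybenzene, via styryllithium 4 (not isolated), via styrylmagnesium bromide 5 (not isolated)
Conditions: t-BuLi (2.0 equiv), Et2O, −78 °C; MgBr2·OEt2 (1.1 equiv), −78 → 0 °C; 3 (1.3 equiv), CuI (5 mol %), THF, −30 → 0 °C
Reagents that add atoms: none
Why: Bromine–lithium exchange on an alkenyl bromide with t-BuLi at −78 °C retains the E geometry; after transmetalation the alkenylmagnesium bromide undergoes CuI-catalysed allylic substitution on 3, in which direct and allylically transposed attack give the same product and the vinylic bromide does not react.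

Step 3
Reactants: 6 (E)-4-(4-bromopenta-1,4-dien-1-yl)-1,2-dimethoxybenzene; 7 4-methoxybenzaldehyde
Product: 9 (±)-(E)-5-(3,4-dimethoxyphenyl)-1-(4-methoxyphenyl)-2-methylidenepent-4-en-1-ol, via dienyllithium 8 (not isolated)
Conditions: t-BuLi (2.0 equiv), Et2O, −78 °C, 15 min; 7 (1.1 equiv), −78 °C; then H2O
Reagents that add atoms: none
Why: Bromine–lithium exchange on a 2-bromoalk-1-ene and 1,2-addition of the alkenyllithium to a non-enolisable aryl aldehyde; exchange at −78 °C is much faster than deprotonation of the doubly allylic C4 methylene, and the carbinol centre C1 is formed racemic at this stage.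

Step 4
Reactants: 9 (±)-(E)-5-(3,4-dimethoxyphenyl)-1-(4-methoxyphenyl)-2-methylidenepent-4-en-1-ol
Product: 10 (S,E)-5-(3,4-dimethoxyphenyl)-1-(4-methoxyphenyl)-2-methylidenepent-4-en-1-ol
Conditions: Ti(OiPr)4 (0.2 equiv), L-(+)-diisopropyl tartrate (0.3 equiv), t-BuOOH (0.65 equiv), 4 Å MS, CH2Cl2, −20 °C
Reagents that add atoms: none
Why: Sharpless kinetic resolution of a secondary allylic alcohol: with L-(+)-diisopropyl tartrate the enantiomer whose carbinol hydrogen lies on the oxygen-delivering face (here the R alcohol) is epoxidised fast, so the S alcohol 10 remains once somewhat more than half of 9 has been consumed; the C5=C6 alkene is no allylic alcohol and is not epoxidised by the Ti(OiPr)4–tartrate–hydroperoxide system.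

Step 5
Reactants: 10 (S,E)-5-(3,4-dimethoxyphenyl)-1-(4-methoxyphenyl)-2-methylidenepent-4-en-1-ol
Product: 11 triethyl{[(S,E)-5-(3,4-dimethoxyphenyl)-1-(4-methoxyphenyl)-2-methylidenepent-4-en-1-yl]oxy}silane
Conditions: Et3SiCl (1.3 equiv), imidazole (2 equiv), DMAP (cat.), CH2Cl2, 0 °C → rt
Reagents that add atoms: chlorotriethylsilane, CC[Si](Cl)(CC)CC
Why: Silylation of a secondary alcohol with a silyl chloride and imidazole; the triethylsilyl group is stable to dialkylboranes, perborate, carbodiimide acylation and the aluminium hydride of step 8, and can later be removed without acid strong enough to ionise the 4-methoxybenzylic position.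

Step 6
Reactants: 11 triethyl{[(S,E)-5-(3,4-dimethoxyphenyl)-1-(4-methoxyphenyl)-2-methylidenepent-4-en-1-yl]oxy}silane
Product: 13 (2S,E)-5-(3,4-dimethoxyphenyl)-2-[(S)-(4-methoxyphenyl)(triethylsilyloxy)methyl]pent-4-en-1-ol, via B-alkyl-9-borabicyclononane 12 (not isolated)
Conditions: 9-BBN (2.0 equiv), THF, 0 °C → rt; then NaBO3·4H2O, THF–H2O, rt
Reagents that add atoms: sodium perborate tetrahydrate, [Na+].[O-]OB=O.O.O.O.O
Why: This is a hydroboration–oxidation with acyclic 1,2-induction, the reaction type established for 2-substituted allylic alcohols and their ethers with 9-borabicyclo[3.3.1]nonane. The B–H bond adds through a four-centre syn transition state, boron to the unsubstituted C3 and hydrogen to C2, and perborate then replaces boron by oxygen with retention, so that C2–H and C3–O are formed and no ring is closed. The new stereocentre C2 is controlled by C1: in the reactive conformer the small C1–H lies near the alkene plane on the side of the =CH2 terminus, under the incoming bicyclic borane, the aryl group stands perpendicular to that plane and the silyloxy group points outward, and the reagent adds to the face opposite the aryl group. After oxidation this places the C1 oxygen and the C2 allyl branch anti, which is the (1S,2S) array of the target. Regioselectivity follows from the 1,1-disubstitution of the alkene and the size of the reagent. The step also needs chemoselectivity over the C5=C6 styrene, which rests on the far lower rate of this borane with 1,2-disubstituted internal alkenes than with 1,1-disubstituted terminal ones. The silyl ether spares a borane equivalent and keeps the product easy to separate from cyclooctane-1,5-diol, and the mild perborate oxidation should leave the silyl ether and both arenes alone.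

Step 7
Reactants: 13 (2S,E)-5-(3,4-dimethoxyphenyl)-2-[(S)-(4-methoxyphenyl)(triethylsilyloxy)methyl]pent-4-en-1-ol; 14 but-2-ynoic acid
Product: 15 (2S,E)-5-(3,4-dimethoxyphenyl)-2-[(S)-(4-methoxyphenyl)(triethylsilyloxy)methyl]pent-4-en-1-yl but-2-ynoate
Conditions: DCC (1.3 equiv), DMAP (0.1 equiv), CH2Cl2, −20 → 0 °C
Reagents that add atoms: none
Why: Steglich esterification; 13 has one free hydroxyl, so no site selectivity is needed, and low temperature with substoichiometric DMAP limits conjugate addition of the nucleophilic catalyst to the ynoate.

Step 8
Reactants: 15 (2S,E)-5-(3,4-dimethoxyphenyl)-2-[(S)-(4-methoxyphenyl)(triethylsilyloxy)methyl]pent-4-en-1-yl but-2-ynoate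
Product: 17 (2S,E)-5-(3,4-dimethoxyphenyl)-2-[(S)-(4-methoxyphenyl)(triethylsilyloxy)methyl]pent-4-en-1-yl (Z)-2-(hydroxymethyl)but-2-enoate, via α-aluminated enoate 16 (not isolated)
Conditions: i-Bu2AlH (1.5 equiv), NMO (1.5 equiv), THF, 0 °C; then CH2O (gas, from paraformaldehyde), 0 °C → rt; aq. potassium sodium tartrate
Reagents that add atoms: formaldehyde, C=O
Why: Conjugate hydroalumination of a 2-ynoate with N-oxide-complexed i-Bu2AlH followed by addition of the alkenylalane to an aldehyde (vinylalumination): hydride and aluminium add syn, hydride to the β-carbon and aluminium to the α-carbon, and the α-carbon then bonds to formaldehyde with retention, so that methyl and ester carbonyl are cis (Z); the complexed hydride reacts faster in the conjugate mode than at the ester carbonyl, and keeping the mixture at or below 0 °C until formaldehyde is present guards the geometry.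

Step 9
Reactants: 17 (2S,E)-5-(3,4-dimethoxyphenyl)-2-[(S)-(4-methoxyphenyl)(triethylsilyloxy)methyl]pent-4-en-1-yl (Z)-2-(hydroxymethyl)but-2-enoate
Product: 18 (2S,E)-5-(3,4-dimethoxyphenyl)-2-[(S)-hydroxy(4-methoxyphenyl)methyl]pent-4-en-1-yl (Z)-2-(hydroxymethyl)but-2-enoate
Conditions: HF·pyridine, pyridine, THF, 0 °C
Reagents that add atoms: none
Why: Fluoride-mediated cleavage of a triethylsilyl ether under pyridine-buffered conditions; no base is present that could move the acyl group from O3 to O1 or isomerise the Z enoate, and the medium is too weakly acidic to ionise the 4-methoxybenzylic alcohol.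

## Compound list

1 | (E)-3-(3,4-dimethoxyphenyl)prop-2-enoic acid (3,4-dimethoxycinnamic acid) | COc1ccc(/C=C/C(=O)O)cc1OC | starting material
2 | (E)-4-(2-bromoethenyl)-1,2-dimethoxybenzene | COc1ccc(/C=C/Br)cc1OC | intermediate
3 | 2,3-dibromoprop-1-ene | C=C(Br)CBr | starting material
4 | [(E)-2-(3,4-dimethoxyphenyl)ethenyl]lithium | [Li]/C=C/c1ccc(OC)c(OC)c1 | intermediate
5 | [(E)-2-(3,4-dimethoxyphenyl)ethenyl]magnesium bromide | Br[Mg]/C=C/c1ccc(OC)c(OC)c1 | intermediate
6 | (E)-4-(4-bromopenta-1,4-dien-1-yl)-1,2-dimethoxybenzene | C=C(Br)C/C=C/c1ccc(OC)c(OC)c1 | intermediate
7 | 4-methoxybenzaldehyde | COc1ccc(C=O)cc1 | starting material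
8 | [(E)-5-(3,4-dimethoxyphenyl)penta-1,4-dien-2-yl]lithium | [Li]C(=C)C/C=C/c1ccc(OC)c(OC)c1 | intermediate
9 | (±)-(E)-5-(3,4-dimethoxyphenyl)-1-(4-methoxyphenyl)-2-methylidenepent-4-en-1-ol (racemic at C1) | C=C(C/C=C/c1ccc(OC)c(OC)c1)C(O)c1ccc(OC)cc1 | intermediate
10 | (S,E)-5-(3,4-dimethoxyphenyl)-1-(4-methoxyphenyl)-2-methylidenepent-4-en-1-ol | C=C(C/C=C/c1ccc(OC)c(OC)c1)[C@H](O)c1ccc(OC)cc1 | intermediate
11 | triethyl{[(S,E)-5-(3,4-dimethoxyphenyl)-1-(4-methoxyphenyl)-2-methylidenepent-4-en-1-yl]oxy}silane | C=C(C/C=C/c1ccc(OC)c(OC)c1)[C@H](O[Si](CC)(CC)CC)c1ccc(OC)cc1 | intermediate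
12 | 9-{(2R,E)-5-(3,4-dimethoxyphenyl)-2-[(S)-(4-methoxyphenyl)(triethylsilyloxy)methyl]pent-4-en-1-yl}-9-borabicyclo[3.3.1]nonane (same spatial arrangement as 13; the descriptor changes because boron ranks below carbon) | B1(C2CCCC1CCC2)C[C@H](C/C=C/c1ccc(OC)c(OC)c1)[C@H](O[Si](CC)(CC)CC)c1ccc(OC)cc1 | intermediate
13 | (2S,E)-5-(3,4-dimethoxyphenyl)-2-[(S)-(4-methoxyphenyl)(triethylsilyloxy)methyl]pent-4-en-1-ol | OC[C@H](C/C=C/c1ccc(OC)c(OC)c1)[C@H](O[Si](CC)(CC)CC)c1ccc(OC)cc1 | intermediate
14 | but-2-ynoic acid | CC#CC(=O)O | starting material
15 | (2S,E)-5-(3,4-dimethoxyphenyl)-2-[(S)-(4-methoxyphenyl)(triethylsilyloxy)methyl]pent-4-en-1-yl but-2-ynoate | CC#CC(=O)OC[C@H](C/C=C/c1ccc(OC)c(OC)c1)[C@H](O[Si](CC)(CC)CC)c1ccc(OC)cc1 | intermediate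
16 | (2S,E)-5-(3,4-dimethoxyphenyl)-2-[(S)-(4-methoxyphenyl)(triethylsilyloxy)methyl]pent-4-en-1-yl (E)-2-[bis(2-methylpropyl)alumanyl]but-2-enoate (methyl cis to the ester carbonyl) | C/C=C(/[Al](CC(C)C)CC(C)C)C(=O)OC[C@H](C/C=C/c1ccc(OC)c(OC)c1)[C@H](O[Si](CC)(CC)CC)c1ccc(OC)cc1 | intermediate
17 | (2S,E)-5-(3,4-dimethoxyphenyl)-2-[(S)-(4-methoxyphenyl)(triethylsilyloxy)methyl]pent-4-en-1-yl (Z)-2-(hydroxymethyl)but-2-enoate | C/C=C(/CO)C(=O)OC[C@H](C/C=C/c1ccc(OC)c(OC)c1)[C@H](O[Si](CC)(CC)CC)c1ccc(OC)cc1 | intermediate
18 | (2S,E)-5-(3,4-dimethoxyphenyl)-2-[(S)-hydroxy(4-methoxyphenyl)methyl]pent-4-en-1-yl (Z)-2-(hydroxymethyl)but-2-enoate | C/C=C(/CO)C(=O)OC[C@H](C/C=C/c1ccc(OC)c(OC)c1)[C@H](O)c1ccc(OC)cc1 | target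

## Step count and least certain steps

Total: 9 steps. Longest linear sequence: 9 steps (1 to 18); 3, 7 and 14 are commercial and enter directly.

Step 6 (key step). The facial discrimination at C2 may be insufficient, because the flat aryl group is a less clear-cut large substituent than the alkyl groups for which the rule is best documented. The hindered alkene may also need long reaction times, during which the borane can begin to add to the C5=C6 styrene and the silyl group can shift from O1 to O3 in the basic oxidation. Fallback, from 10 back to 15:
- The free carbinol 10 is hydroborated directly with excess 9-BBN (the hydroxyl first forms an O-boryl ether) and oxidised with NaBO3·4H2O to (1S,2S)-2-[(E)-3-(3,4-dimethoxyphenyl)prop-2-en-1-yl]-1-(4-methoxyphenyl)propane-1,3-diol F1. This is the substrate type on which the anti rule is most firmly based, and at the diol stage the diastereomers can be separated and the relative configuration checked.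
- The primary hydroxyl of F1 is acylated selectively with 14 (DCC, DMAP cat., −20 °C) to (2S,E)-5-(3,4-dimethoxyphenyl)-2-[(S)-hydroxy(4-methoxyphenyl)methyl]pent-4-en-1-yl but-2-ynoate F2.
- Silylation of F2 (Et3SiCl, imidazole) returns to 15.

The change is one of substrate and order (induction from an O-boryl carbinol, hydroxyl differentiation by acylation), not only of the borane.

Step 8. The Z geometry may erode through equilibration of the α-aluminated enoate via its allenolate form before formaldehyde is captured; free i-Bu2AlH may reduce the ester in the 1,2 sense; and capture of monomeric formaldehyde may be inefficient. Fallback, from 15 back to 17: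
- Pd(PPh3)4-catalysed syn hydrostannation with Bu3SnH places tin on the α-carbon and gives (2S,E)-5-(3,4-dimethoxyphenyl)-2-[(S)-(4-methoxyphenyl)(triethylsilyloxy)methyl]pent-4-en-1-yl (E)-2-(tributylstannyl)but-2-enoate F3.
- Iododestannylation (I2, CH2Cl2, 0 °C) gives, with retention, (2S,E)-5-(3,4-dimethoxyphenyl)-2-[(S)-(4-methoxyphenyl)(triethylsilyloxy)methyl]pent-4-en-1-yl (E)-2-iodobut-2-enoate F4.
- Stille coupling of F4 with (tributylstannyl)methanol (Pd(PPh3)4, dioxane, 80 °C) installs the hydroxymethyl group and gives 17.

No aluminium hydride meets the ester, and the geometry is carried by configurationally stable alkenyl tin and iodine compounds.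

Step 4. Epoxidation of the 2-substituted, aryl-flanked allylic alcohol may be slow or may discriminate poorly between the enantiomers, so that high enantiomeric purity is reached only at high conversion. The Lewis-acidic titanium may also ionise the 4-methoxybenzylic carbinol. At best half of 9 is used. Fallback, from 9 back to 10:
- Oxidation with MnO2 (CH2Cl2, rt) gives (E)-5-(3,4-dimethoxyphenyl)-1-(4-methoxyphenyl)-2-methylidenepent-4-en-1-one F5.
- F5 is reduced with catecholborane and 2-methyl-CBS-oxazaborolidine (toluene, −78 °C) to 10.

The R catalyst is expected to give 10 if the coplanar 4-methoxyphenyl group acts as the larger substituent. Because both carbonyl substituents are branched sp2 groups, sense and level of induction would first have to be established, which is why this is not the main route.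

Step 3. Proton transfer from the doubly allylic C4 methylene to the alkenyllithium or to t-BuLi may compete with exchange and addition, which would give reduced and isomerised dienes. Fallback, from 6 and 7 back to 9: Nozaki–Hiyama–Kishi coupling (CrCl2 3 equiv, NiCl2 2 mol %, DMF, rt), in which a non-basic alkenylchromium reagent adds to the aldehyde. This fallback makes no new compound (F0).

## Further compounds

F1 | step 6 | (1S,2S)-2-[(E)-3-(3,4-dimethoxyphenyl)prop-2-en-1-yl]-1-(4-methoxyphenyl)propane-1,3-diol | OC[C@H](C/C=C/c1ccc(OC)c(OC)c1)[C@H](O)c1ccc(OC)cc1
F2 | step 6 | (2S,E)-5-(3,4-dimethoxyphenyl)-2-[(S)-hydroxy(4-methoxyphenyl)methyl]pent-4-en-1-yl but-2-ynoate | CC#CC(=O)OC[C@H](C/C=C/c1ccc(OC)c(OC)c1)[C@H](O)c1ccc(OC)cc1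
F3 | step 8 | (2S,E)-5-(3,4-dimethoxyphenyl)-2-[(S)-(4-methoxyphenyl)(triethylsilyloxy)methyl]pent-4-en-1-yl (E)-2-(tributylstannyl)but-2-enoate | C/C=C(/[Sn](CCCC)(CCCC)CCCC)C(=O)OC[C@H](C/C=C/c1ccc(OC)c(OC)c1)[C@H](O[Si](CC)(CC)CC)c1ccc(OC)cc1
F4 | step 8 | (2S,E)-5-(3,4-dimethoxyphenyl)-2-[(S)-(4-methoxyphenyl)(triethylsilyloxy)methyl]pent-4-en-1-yl (E)-2-iodobut-2-enoate | C/C=C(/I)C(=O)OC[C@H](C/C=C/c1ccc(OC)c(OC)c1)[C@H](O[Si](CC)(CC)CC)c1ccc(OC)cc1
F5 | step 4 | (E)-5-(3,4-dimethoxyphenyl)-1-(4-methoxyphenyl)-2-methylidenepent-4-en-1-one | C=C(C/C=C/c1ccc(OC)c(OC)c1)C(=O)c1ccc(OC)cc1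
F0 | step 3 | none | none
A1 | alternative 1 | (2S,E)-5-(3,4-dimethoxyphenyl)-2-[(S)-(4-methoxyphenyl)(triethylsilyloxy)methyl]pent-4-en-1-yl (Z)-2-(hydroxymethyl)but-2-enoate | C/C=C(/CO)C(=O)OC[C@H](C/C=C/c1ccc(OC)c(OC)c1)[C@H](O[Si](CC)(CC)CC)c1ccc(OC)cc1
A2 | alternative 2 | ethyl (E)-5-(3,4-dimethoxyphenyl)-2-(4-methoxybenzoyl)pent-4-enoate (racemic) | CCOC(=O)C(C/C=C/c1ccc(OC)c(OC)c1)C(=O)c1ccc(OC)cc1
A3 | alternative 2 | ethyl (2R,E)-5-(3,4-dimethoxyphenyl)-2-[(S)-hydroxy(4-methoxyphenyl)methyl]pent-4-enoate | CCOC(=O)[C@H](C/C=C/c1ccc(OC)c(OC)c1)[C@H](O)c1ccc(OC)cc1
A4 | alternative 3 | (R)-1-(3,4-dimethoxyphenyl)prop-2-en-1-yl (S)-3-hydroxy-3-(4-methoxyphenyl)propanoate | C=C[C@@H](OC(=O)C[C@H](O)c1ccc(OC)cc1)c1ccc(OC)c(OC)c1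
A5 | alternative 3 | (2R,E)-5-(3,4-dimethoxyphenyl)-2-[(S)-hydroxy(4-methoxyphenyl)methyl]pent-4-enoic acid | OC(=O)[C@H](C/C=C/c1ccc(OC)c(OC)c1)[C@H](O)c1ccc(OC)cc1
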